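**Plan**
- Retrosynthesis: the oxane is opened at O1–C2 (the benzylic ether bond), then the chain is cut at C2–C3 and at C5–C6.
- Feature used: in the oxane ring (O1, C2–C6), C3–C4(OH)–C5 is a glycerol-like three-carbon piece that can be electrophilic at both CH2 ends. C2 (bearing the 3,4-dihydroxy-5-methoxyphenyl ring) and C6 (bearing the 3,4-dihydroxyphenylethyl chain) are both attached to O1, so each can be carried as a 1,3-dithiane, i.e. a masked carbonyl used as an acyl anion.
- Forward: two benzyl-protected dithianes are made from their aldehydes and joined to (R)-epichlorohydrin in one flask (C2–C3 first, then C5–C6). This gives the open C2–C6 chain; no ring is formed there.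
- Both dithianes are then hydrolysed, the two ketones reduced, the oxane closed last at O1–C2, and the benzyl ethers removed.
- Stereochemistry: C4 is C2 of (R)-epichlorohydrin, which is never a reacting centre. C6 comes from C4-hydroxyl-directed syn reduction. C2 is set on ring closure through the benzylic cation, which leads to the diequatorial 2,6-cis oxane with the C4 hydroxyl axial.

Key step: step 6

Remark on the chemistry: in the open-chain heptane names, C1, C3 and C5 are the carbons that become C2, C4 and C6 of the oxane; compounds 1, 3, 5 and 9 are taken as purchased.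

**Route**

Step 1
Reactants: 1 3,4-dihydroxy-5-methoxybenzaldehyde (5-hydroxyvanillin)
Product: 2 3,4-bis(benzyloxy)-5-methoxybenzaldehyde
Conditions: BnBr (2.3 equiv), K2CO3, DMF, 50 °C, N2
Reagents that add atoms: benzyl bromide, BrCc1ccccc1
Why: Williamson ether synthesis, in which both phenoxides are O-benzylated while the aldehyde is inert to carbonate.

Step 2
Reactants: 2 3,4-bis(benzyloxy)-5-methoxybenzaldehyde; 3 propane-1,3-dithiol
Product: 4 2-[3,4-bis(benzyloxy)-5-methoxyphenyl]-1,3-dithiane
Conditions: BF3·OEt2 (cat.), CH2Cl2, 0 °C → rt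
Reagents that add atoms: none
Why: Lewis-acid-catalysed dithioacetalisation of an aromatic aldehyde (the first half of Corey–Seebach umpolung), which aryl benzyl ethers tolerate at this temperature.

Step 3
Reactants: 5 3-(3,4-dihydroxyphenyl)propanoic acid
Product: 6 benzyl 3-[3,4-bis(benzyloxy)phenyl]propanoate
Conditions: BnBr (3.4 equiv), K2CO3, DMF, 60 °C, N2
Reagents that add atoms: benzyl bromide, BrCc1ccccc1
Why: exhaustive Williamson-type O-alkylation of the two phenoxides and the carboxylate, so that acid and catechol are protected in one operation.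

Step 4
Reactants: 6 benzyl 3-[3,4-bis(benzyloxy)phenyl]propanoate
Product: 7 3-[3,4-bis(benzyloxy)phenyl]propanal
Conditions: DIBAL-H (1.1 equiv), CH2Cl2, −78 °C; MeOH, then aq. Rochelle salt
Reagents that add atoms: none
Why: partial DIBAL-H reduction of an ester, whose tetrahedral aluminium hemiacetal persists at −78 °C and releases the aldehyde only on work-up.

Step 5
Reactants: 7 3-[3,4-bis(benzyloxy)phenyl]propanal; 3 propane-1,3-dithiol
Product: 8 2-{2-[3,4-bis(benzyloxy)phenyl]ethyl}-1,3-dithiane
Conditions: BF3·OEt2 (cat.), CH2Cl2, 0 °C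
Reagents that add atoms: none
Why: Lewis-acid-catalysed dithioacetalisation of an aliphatic aldehyde, fast at 0 °C and without effect on the benzyl ethers.

Step 6
Reactants: 4 2-[3,4-bis(benzyloxy)-5-methoxyphenyl]-1,3-dithiane; 9 (R)-epichlorohydrin [(2R)-2-(chloromethyl)oxirane]; 8 2-{2-[3,4-bis(benzyloxy)phenyl]ethyl}-1,3-dithiane
Product: 14 (2S)-1-{2-[3,4-bis(benzyloxy)-5-methoxyphenyl]-1,3-dithian-2-yl}-3-(2-{2-[3,4-bis(benzyloxy)phenyl]ethyl}-1,3-dithian-2-yl)propan-2-ol, via lithiated aryl dithiane 10 (not isolated), via chlorohydrin lithium alkoxide 11 (not isolated), via aryl dithianyl epoxide 12 (not isolated), via lithiated arylethyl dithiane 13 (not isolated)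
Conditions: 4, n-BuLi (1.05 equiv), THF, −78 → −30 °C; 9 (1.0 equiv), −78 → −30 °C, then rt; recool to −78 °C, add 13 (from 8, n-BuLi, THF, −30 °C, second flask) and DMPU, → 0 °C; aq. NH4Cl
Reagents that add atoms: none
Why: This is Corey–Seebach umpolung used twice on one bis-electrophile: the soft 2-lithio-2-aryl dithiane 10 opens the oxirane of 9 at its CH2 terminus by SN2 (C2–C3 bond) to give chlorohydrin alkoxide 11, which on warming closes by 3-exo-tet Williamson displacement of chloride to the new terminal epoxide 12, and the more nucleophilic 2-alkyl anion 13 then opens 12 at its CH2 (C5–C6 bond). The closest known reaction type is the one-flask epichlorohydrin linchpin coupling of two different lithiated 1,3-dithianes. No ring remains in 14; the only ring closed on the way is the transient oxirane of 12. No stereocentre is created: the carbinol carbon is C2 of epichlorohydrin, which is never attacked, so its configuration is carried over and reads S in 14 only because the CIP ranks of its two CH2 arms change. The step needs 10 to open the epoxide instead of displacing chloride directly (which would lead into the enantiomeric series), and it needs one anion per electrophilic site. The first is secured by the much higher SN2 reactivity of the strained oxirane CH2 at low temperature; the second by equimolar 9, by the fact that 11 closes only after the cold anion 10 is consumed, and by the order of addition, which also fixes which arm carries which aryl group.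

Step 7
Reactants: 14 (2S)-bis-dithiane carbinol
Product: 15 (3S)-1-[3,4-bis(benzyloxy)-5-methoxyphenyl]-7-[3,4-bis(benzyloxy)phenyl]-3-hydroxyheptane-1,5-dione
Conditions: MeI (excess), CaCO3, MeCN/H2O (9:1), 45 °C
Reagents that add atoms: water, O
Why: alkylative dithioacetal hydrolysis, in which S-methylation makes each dithiane a sulfonium leaving group and buffered water delivers the ketone under conditions that are neither oxidising nor acidic, so the benzyl ethers, the electron-rich rings and the β-hydroxy ketone (no elimination) should survive.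

Step 8
Reactants: 15 (3S)-3-hydroxy-1,5-diketone
Product: 16 (1S,3S,5S)-1-[3,4-bis(benzyloxy)-5-methoxyphenyl]-7-[3,4-bis(benzyloxy)phenyl]heptane-1,3,5-triol
Conditions: Et2BOMe (2.5 equiv), THF/MeOH (4:1), −78 °C; NaBH4, −78 → −30 °C; AcOH, then MeOH co-evaporation (boron leaves as Et2BOMe)
Reagents that add atoms: none
Why: Narasaka–Prasad reduction, in which the C3 diethylborinate chelates a β-carbonyl in a half-chair and borohydride adds axially from outside, setting C5 syn to C3 (and C1 likewise, although a C1 epimer is harmless because step 9 re-sets that centre), with excess Et2BOMe keeping a borinate on C3 available for the second ketone once the first new carbinol is itself borylated.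

Step 9
Reactants: 16 (1S,3S,5S)-triol
Product: 17 (2S,4S,6S)-2-[3,4-bis(benzyloxy)-5-methoxyphenyl]-6-{2-[3,4-bis(benzyloxy)phenyl]ethyl}oxan-4-ol
Conditions: p-TsOH·H2O (10 mol %), CH2Cl2, rt
Reagents that add atoms: none
Why: acid-catalysed SN1 cycloetherification, in which the benzylic carbinol ionises to a cation stabilised by the para oxygen and the C5 hydroxyl traps it through a chair with aryl and arylethyl equatorial; since the benzylic C–O bond of the product can re-ionise, the diequatorial 2,6-cis oxane with axial C4–OH is both the kinetic and the thermodynamic product whatever the configuration at C1 of 16, and C4 and C6 are not touched.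

Step 10
Reactants: 17 (2S,4S,6S)-tetra-O-benzyl oxanol
Product: 18 (2S,4S,6S)-2-(3,4-dihydroxy-5-methoxyphenyl)-6-[2-(3,4-dihydroxyphenyl)ethyl]oxan-4-ol
Conditions: H2 (1 atm), 10% Pd/C, EtOAc/MeOH, rt; work-up under argon
Reagents that add atoms: none
Why: hydrogenolysis of the four aryl benzyl ethers over palladium at atmospheric pressure, under which the cyclic benzylic ether C2–O1 and the aryl methyl ether should persist, as is usual for 2-aryl oxanes and flavans.

**Compound list**

1 | 3,4-dihydroxy-5-methoxybenzaldehyde (5-hydroxyvanillin) | COc1cc(C=O)cc(O)c1O | starting material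
2 | 3,4-bis(benzyloxy)-5-methoxybenzaldehyde | COc1cc(C=O)cc(OCc2ccccc2)c1OCc1ccccc1 | intermediate
3 | propane-1,3-dithiol | SCCCS | starting material
4 | 2-[3,4-bis(benzyloxy)-5-methoxyphenyl]-1,3-dithiane | COc1cc(C2SCCCS2)cc(OCc2ccccc2)c1OCc1ccccc1 | intermediate
5 | 3-(3,4-dihydroxyphenyl)propanoic acid | OC(=O)CCc1ccc(O)c(O)c1 | starting material
6 | benzyl 3-[3,4-bis(benzyloxy)phenyl]propanoate | O=C(CCc1ccc(OCc2ccccc2)c(OCc2ccccc2)c1)OCc1ccccc1 | intermediate
7 | 3-[3,4-bis(benzyloxy)phenyl]propanal | O=CCCc1ccc(OCc2ccccc2)c(OCc2ccccc2)c1 | intermediate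
8 | 2-{2-[3,4-bis(benzyloxy)phenyl]ethyl}-1,3-dithiane | C1(CCc2ccc(OCc3ccccc3)c(OCc3ccccc3)c2)SCCCS1 | intermediate
9 | (R)-epichlorohydrin, (2R)-2-(chloromethyl)oxirane | ClC[C@H]1CO1 | starting material
10 | 2-lithio-2-[3,4-bis(benzyloxy)-5-methoxyphenyl]-1,3-dithiane | [Li]C1(c2cc(OC)c(OCc3ccccc3)c(OCc3ccccc3)c2)SCCCS1 | intermediate
11 | lithium (2R)-1-chloro-3-{2-[3,4-bis(benzyloxy)-5-methoxyphenyl]-1,3-dithian-2-yl}propan-2-olate | ClC[C@H](O[Li])CC1(c2cc(OC)c(OCc3ccccc3)c(OCc3ccccc3)c2)SCCCS1 | intermediate
12 | 2-[3,4-bis(benzyloxy)-5-methoxyphenyl]-2-{[(2R)-oxiran-2-yl]methyl}-1,3-dithiane | C1[C@H](O1)CC2(c3cc(OC)c(OCc4ccccc4)c(OCc4ccccc4)c3)SCCCS2 | intermediate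
13 | 2-lithio-2-{2-[3,4-bis(benzyloxy)phenyl]ethyl}-1,3-dithiane | [Li]C1(CCc2ccc(OCc3ccccc3)c(OCc3ccccc3)c2)SCCCS1 | intermediate
14 | (2S)-1-{2-[3,4-bis(benzyloxy)-5-methoxyphenyl]-1,3-dithian-2-yl}-3-(2-{2-[3,4-bis(benzyloxy)phenyl]ethyl}-1,3-dithian-2-yl)propan-2-ol | COc1cc(C2(C[C@@H](O)CC3(CCc4ccc(OCc5ccccc5)c(OCc5ccccc5)c4)SCCCS3)SCCCS2)cc(OCc2ccccc2)c1OCc1ccccc1 | intermediate
15 | (3S)-1-[3,4-bis(benzyloxy)-5-methoxyphenyl]-7-[3,4-bis(benzyloxy)phenyl]-3-hydroxyheptane-1,5-dione | COc1cc(C(=O)C[C@@H](O)CC(=O)CCc2ccc(OCc3ccccc3)c(OCc3ccccc3)c2)cc(OCc2ccccc2)c1OCc1ccccc1 | intermediate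
16 | (1S,3S,5S)-1-[3,4-bis(benzyloxy)-5-methoxyphenyl]-7-[3,4-bis(benzyloxy)phenyl]heptane-1,3,5-triol | COc1cc([C@@H](O)C[C@@H](O)C[C@@H](O)CCc2ccc(OCc3ccccc3)c(OCc3ccccc3)c2)cc(OCc2ccccc2)c1OCc1ccccc1 | intermediate
17 | (2S,4S,6S)-2-[3,4-bis(benzyloxy)-5-methoxyphenyl]-6-{2-[3,4-bis(benzyloxy)phenyl]ethyl}oxan-4-ol | COc1cc([C@@H]2C[C@@H](O)C[C@H](CCc3ccc(OCc4ccccc4)c(OCc4ccccc4)c3)O2)cc(OCc2ccccc2)c1OCc1ccccc1 | intermediate
18 | (2S,4S,6S)-2-(3,4-dihydroxy-5-methoxyphenyl)-6-[2-(3,4-dihydroxyphenyl)ethyl]oxan-4-ol | COc1cc([C@@H]2C[C@@H](O)C[C@H](CCc3ccc(O)c(O)c3)O2)cc(O)c1O | target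

**Step count**

Total: 10 steps. Longest linear sequence: 8 steps (steps 3–10, from 5).

**Steps most likely to fail**

Step 6. The three components may scramble. If alkoxide 11 closes while some anion 10 is still present, the symmetric double adduct of the aryl dithiane forms; if closure is incomplete when 13 is added, 13 is lost to proton transfer and unreacted chlorohydrin remains. The fallback runs the linchpin as two separate alkylations with a purified epoxide. It sets out from 4 and 9: anion 10 is added to 9 at −78 °C and the mixture is quenched cold to give (2R)-1-chloro-3-{2-[3,4-bis(benzyloxy)-5-methoxyphenyl]-1,3-dithian-2-yl}propan-2-ol F1. K2CO3 in MeOH closes F1 to epoxide 12, here isolated and purified. Compound 12 is then opened by anion 13 (from 8, n-BuLi, THF/DMPU), and the route is rejoined at 14.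

Step 8. Facial selectivity at C5 may be poor if the single C3 borinate is tied up with the aryl ketone, or with the first-formed carbinol, so that hydride reaches the aliphatic ketone without direction. The fallback takes stereocontrol away from C3-directed hydride delivery. It sets out from 15: Noyori-type asymmetric transfer hydrogenation [RuCl(p-cymene)((S,S)-TsDPEN), HCO2H/Et3N] reduces aryl ketones and leaves dialkyl ketones. Under catalyst control it is expected to give (1S,3R)-1-[3,4-bis(benzyloxy)-5-methoxyphenyl]-7-[3,4-bis(benzyloxy)phenyl]-1,3-dihydroxyheptan-5-one F2. This δ-hydroxy ketone closes to its lactol, (4R,6S)-6-[3,4-bis(benzyloxy)-5-methoxyphenyl]-2-{2-[3,4-bis(benzyloxy)phenyl]ethyl}oxane-2,4-diol F3. Et3SiH with catalytic TMSOTf in CH2Cl2 at −78 °C then reduces the derived oxocarbenium ion by axial hydride attack, which puts the arylethyl chain equatorial and cis to the aryl group. The route is rejoined at 17, bypassing 16 and step 9.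

Step 9. The benzylic cation may lose a proton (E1) to a styrene, whose allylic C3 hydroxyl can then ionise and be lost, before the C5 hydroxyl traps the cation. The fallback closes the ring at the oxocarbenium level instead. It sets out from 16: activated MnO2 in CH2Cl2 oxidises only the benzylic carbinol, giving (3S,5S)-1-[3,4-bis(benzyloxy)-5-methoxyphenyl]-7-[3,4-bis(benzyloxy)phenyl]-3,5-dihydroxyheptan-1-one F4. F4 is in equilibrium with its lactol, (4S,6S)-2-[3,4-bis(benzyloxy)-5-methoxyphenyl]-6-{2-[3,4-bis(benzyloxy)phenyl]ethyl}oxane-2,4-diol F5. Et3SiH with catalytic TMSOTf in CH2Cl2 at −78 °C reduces the aryl-stabilised oxocarbenium ion by axial hydride delivery, and the route is rejoined at 17.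

**Further compounds**

F1 | step 6 | (2R)-1-chloro-3-{2-[3,4-bis(benzyloxy)-5-methoxyphenyl]-1,3-dithian-2-yl}propan-2-ol | ClC[C@H](O)CC1(c2cc(OC)c(OCc3ccccc3)c(OCc3ccccc3)c2)SCCCS1
F2 | step 8 | (1S,3R)-1-[3,4-bis(benzyloxy)-5-methoxyphenyl]-7-[3,4-bis(benzyloxy)phenyl]-1,3-dihydroxyheptan-5-one | COc1cc([C@@H](O)C[C@@H](O)CC(=O)CCc2ccc(OCc3ccccc3)c(OCc3ccccc3)c2)cc(OCc2ccccc2)c1OCc1ccccc1
F3 | step 8 | (4R,6S)-6-[3,4-bis(benzyloxy)-5-methoxyphenyl]-2-{2-[3,4-bis(benzyloxy)phenyl]ethyl}oxane-2,4-diol (lactol of F2, anomeric mixture) | COc1cc([C@@H]2C[C@@H](O)CC(O)(CCc3ccc(OCc4ccccc4)c(OCc4ccccc4)c3)O2)cc(OCc2ccccc2)c1OCc1ccccc1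
F4 | step 9 | (3S,5S)-1-[3,4-bis(benzyloxy)-5-methoxyphenyl]-7-[3,4-bis(benzyloxy)phenyl]-3,5-dihydroxyheptan-1-one | COc1cc(C(=O)C[C@@H](O)C[C@@H](O)CCc2ccc(OCc3ccccc3)c(OCc3ccccc3)c2)cc(OCc2ccccc2)c1OCc1ccccc1
F5 | step 9 | (4S,6S)-2-[3,4-bis(benzyloxy)-5-methoxyphenyl]-6-{2-[3,4-bis(benzyloxy)phenyl]ethyl}oxane-2,4-diol (lactol of F4, anomeric mixture) | COc1cc(C2(O)C[C@@H](O)C[C@H](CCc3ccc(OCc4ccccc4)c(OCc4ccccc4)c3)O2)cc(OCc2ccccc2)c1OCc1ccccc1
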